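## The problem

Lepadin H is a cis-fused decahydroquinoline (ring A: N1, C2, C3, C4, C4a, C8a; ring B: C4a, C5–C8, C8a) with a C2 methyl, a C3 (2E,4E)-octa-2,4-dienoate and a C5 5-hydroxyoctyl chain. From the SMILES the configuration is 2S,3R,4aS,5S,8aR,5'R. The hydrogens at C2, C4a, C5 and C8a all lie on one face and H3 on the other. N1, C4 and the chain are therefore all cis on ring B, with the chain on the concave side, and the C2/C3 amino alcohol is trans; the C5 configuration has to be set kinetically, not by equilibration. C2 and C5 flank the ring fusion on the same face, so once present they can together send reagents to the opposite face at C8a and C4a, and C2 can also control C3. C5' lies four methylenes from any other stereocentre and can only come from a separate chiral building block. In connectivity, the heteroatom-bearing carbons C3 (O) and C8a (N) are 1,4-related across C4–C4a, a pattern that aldol or Mannich logic does not give. The feature that makes the key step possible is this array C3–C4–C4a–C8a with the ring-A nitrogen on the carbon next to C3. It is the retron of an oxidised 2-(1-aminoalkyl)furan: C3 and C8a are the furan α-carbons, C4–C4a is the furan β,β-bond, and ring B is fused at the furan 4,5-bond as a 4,5,6,7-tetrahydrobenzofuran. The dienoate does not survive hydrogenation, hydride or nucleophiles and must come after all reductions. The secondary amine next to the ester (O→N acyl shift), the two secondary hydroxyls and the epimerisable α-amino ketone intermediates dictate the protecting groups and the order of steps.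

## Retrosynthesis

**Ester and protecting groups.** Target 22 is taken back to its N-Boc, O-TBS form 21. The C3–O bond of 21 is then cut with inversion, giving the cis-alcohol 19 and acid 20 (Mitsunobu). Hydride delivery to an N-acyl-2-methylpiperidin-3-one gives the cis-alcohol by itself, so the inversion that is needed anyway is merged with the acylation. Acylating a trans-alcohol would instead require a reduction against the inherent bias. The forward step must achieve SN2 at a hindered carbinol without elimination.

**Three hydrogens from one face.** H3, H4a and H8a are removed in turn (19 ⇒ ketone 18 ⇒ enone 17 ⇒ hemiaminal 15). This leaves a flat ring A whose only stereocentres are C2 and C5. Both sit on the same face, so the three reductions are asked only to come from the other face.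

**N1–C8a bond (key).** Hemiaminal 15 is the aza-Achmatowicz product of furan 13. The cut removes the N1–C8a bond and restores the furan oxygen between C3 and C8a. A reductive amination of a saturated amino diketone would need C4a preset and would pass through an aromatisable α-amino ketone imine. The furan instead erases C4a and C8a, is robust, and delivers the right oxidation level at C3, C4, C4a and C8a. The precursor is an aromatic bicycle with only C2, C5 and C5' as stereocentres.

**C4–C4a bond.** Furan 13 comes from 1,4-diketone 12 (Paal–Knorr). In 12 the C4–C4a bond joins two enolate α-carbons, so it is made by oxidative cross-coupling of enol silanes 8 and 11. Alkylation of an enolate with an alanine-derived halomethyl ketone would suffer proton transfer and carbonyl attack. The forward step needs cross-selectivity, which rests on the different oxidation potentials of 8 (trisubstituted) and 11 (terminal, used in excess). The regiochemistry of both partners is fixed by how they are made.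

**C5–C1' bond and the alanine unit.** Enol silane 8 arises from cyclohex-2-en-1-one 4 and alkene 3 by catalytic asymmetric conjugate addition with enolate trapping. One operation sets C5 under catalyst control and delivers the enolate regiospecifically at C4a. Enol silane 11 comes from methyl ketone 10, made from the commercial alanine amide 9, which supplies C2.

**C3'–C4' bond.** Alkene 3 is the TBS ether of alcohol 2, obtained by allyl Grignard opening of (R)-epoxide 1, which supplies C5'.

## Roads not taken

Alternative 1: The most obvious cut is N1–C8a and C4–C4a back to cyclohexane-1,3-dione and an alanine-derived 3-amino-2-(benzyloxy)butyl electrophile. Their union gives the vinylogous amide (2S,3R)-3-(benzyloxy)-2-methyl-2,3,4,6,7,8-hexahydroquinolin-5(1H)-one A1. The forward key step is hydrogenation of its tetrasubstituted C4a=C8a bond to the cis-fused 5-ketone. The chain must then be grown on the C5 carbonyl of a ring that is already saturated (olefination, homologation, a second hydrogenation), and C5 is set late with ring-fusion control only. The anti amino alcohol C2/C3 also has to be made stereoselectively in an open chain. The chosen plan brings C5 with its complete chain in one catalytic step and never makes C3 in an acyclic setting.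

Alternative 2: Cut C4a–C8a and C5–C6 (intramolecular Diels–Alder). The substrate would be methyl (2Z,5R,6S)-6-[(1E)-buta-1,3-dien-1-yl(tert-butoxycarbonyl)amino]-5-[(tert-butyldimethylsilyl)oxy]hept-2-enoate A2. Heating would close both rings to methyl (2S,3R,4aS,5S,8aR)-1-(tert-butoxycarbonyl)-3-[(tert-butyldimethylsilyl)oxy]-2-methyl-1,2,3,4,4a,5,6,8a-octahydroquinoline-5-carboxylate A3, the Z-enoate giving cis fusion and the C4a/C5 cis relation. The cascade is attractive, but the free amine needed to make the dienyl carbamate cannot coexist with the enoate (aza-Michael closure to a pyrrolidine). This forces a long run-up. Facial selectivity rests on the conformational bias of a tether alone. The one-carbon ester of A3 must still be converted into the eight-carbon chain, about five further steps.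

Alternative 3: Cut every ring C–H bond and hydrogenate an aromatic precursor, (4R)-8-(3-hydroxy-2-methylquinolin-5-yl)oct-7-yn-4-ol A4 (Friedländer condensation, Sonogashira coupling). A catalyst-controlled reduction of the pyridine ring and then an all-cis reduction of the carbocycle would aim at 19 after protecting-group adjustment. All four hydrogens H2, H4a, H5 and H8a on one face suit this, but the ring has no stereocentre to start from. The absolute configuration of five centres would rest on one asymmetric hydrogenation of a 3-oxygenated quinoline, C–O hydrogenolysis threatens, and C5' is too remote to help. The chosen plan takes C2 and C5 from reliable sources and uses them in a matched sense.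

Key step: step 8

Remark: positions are given in lepadin numbering throughout; TBS = tert-butyldimethylsilyl, TBSO = TBS-oxy, Boc = tert-butoxycarbonyl. Hemiaminal 15 is written in its closed form; its C8a epimers and the open form 14 serve equally in step 9.

## Route

Step 1
Reactants: 1 (2R)-2-propyloxirane
Product: 2 (4R)-oct-7-en-4-ol
Conditions: allylMgCl, CuI (10 mol%), THF, −30 → 0 °C; aq. NH4Cl
Reagents that add atoms: allylmagnesium chloride, C=CC[Mg]Cl
Why: Copper-catalysed Grignard opening of a terminal epoxide at the CH2 carbon (SN2); the carbinol carbon is not touched, so the R configuration of 1 becomes C5' of the target.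

Step 2
Reactants: 2 (4R)-oct-7-en-4-ol
Product: 3 tert-butyldimethyl{[(4R)-oct-7-en-4-yl]oxy}silane
Conditions: TBSCl, imidazole, DMF, rt
Reagents that add atoms: tert-butyldimethylsilyl chloride, CC(C)(C)[Si](C)(C)Cl
Why: Standard silylation; the TBS ether should tolerate the organozinc, oxidative, Lewis-acid and hydride steps and falls together with Boc in step 13.

Step 3
Reactants: 3 tert-butyldimethyl{[(4R)-oct-7-en-4-yl]oxy}silane, 4 cyclohex-2-en-1-one
Product: 8 (3S)-3-[(5R)-5-(TBSO)octyl]-1-[(trimethylsilyl)oxy]cyclohex-1-ene, via alkyldiethylborane 5 (not isolated), via dialkylzinc 6 (not isolated), via zinc enolate 7 (not isolated)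
Conditions: Et2BH, Et2O, 0 °C → rt; Et2Zn, 0 °C, then vacuum; 4, Cu(OTf)2 (2 mol%), L* (4 mol%), toluene, −30 °C; TMSOTf, −30 → 0 °C (L* = (S)-1,1'-binaphthyl-2,2'-diyl N,N-bis[(R)-1-phenylethyl]phosphoramidite)
Reagents that add atoms: trimethylsilyl trifluoromethanesulfonate, C[Si](C)(C)OS(=O)(=O)C(F)(F)F
Why: Anti-Markovnikov hydroboration and boron–zinc exchange give the functionalised dialkylzinc; copper–phosphoramidite-catalysed asymmetric conjugate addition sets C5, expected S with the (S,R,R) ligand by analogy with simple dialkylzincs. TMSOTf traps the zinc enolate regiospecifically, so the enol ether double bond is C8a=C4a.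

Step 4
Reactants: 9 tert-butyl N-[(2S)-1-[methoxy(methyl)amino]-1-oxopropan-2-yl]carbamate
Product: 10 tert-butyl N-[(2S)-3-oxobutan-2-yl]carbamate
Conditions: MeMgBr (3 equiv), THF, 0 °C; aq. NH4Cl
Reagents that add atoms: methylmagnesium bromide, C[Mg]Br
Why: Ketone synthesis from an N-methoxy-N-methylamide; the chelated tetrahedral adduct survives until work-up, so no tertiary alcohol forms. The carbamate is deprotonated first, which shields the α-hydrogen at C2.

Step 5
Reactants: 10 tert-butyl N-[(2S)-3-oxobutan-2-yl]carbamate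
Product: 11 tert-butyl N-[(2S)-3-[(trimethylsilyl)oxy]but-3-en-2-yl]carbamate
Conditions: LiHMDS (2.2 equiv), THF, −78 °C; TMSCl (1.1 equiv); cold aq. NaHCO3
Reagents that add atoms: chlorotrimethylsilane, C[Si](C)(C)Cl
Why: Kinetic enolisation of the N-lithiated carbamate takes a methyl hydrogen, because the α-CH next to the nitrogen anion is deactivated; O-silylation fixes the terminal enol ether with C2 untouched.

Step 6
Reactants: 8 (3S)-3-[(5R)-5-(TBSO)octyl]-1-[(trimethylsilyl)oxy]cyclohex-1-ene, 11 tert-butyl N-[(2S)-3-[(trimethylsilyl)oxy]but-3-en-2-yl]carbamate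
Product: 12 tert-butyl N-[(2S)-4-{(1R,2S)-2-[(5R)-5-(TBSO)octyl]-6-oxocyclohexyl}-3-oxobutan-2-yl]carbamate
Conditions: (NH4)2Ce(NO3)6 (2.2 equiv), NaHCO3, 11 (3 equiv), MeCN, −20 °C
Reagents that add atoms: none
Why: Oxidative cross-coupling of two enol silanes: the tetravalent cerium salt oxidises the more electron-rich trisubstituted enol ether 8 to the α-keto radical at C4a, which adds to the terminal carbon (C4) of 11 held in excess; a second one-electron oxidation and desilylation give the 1,4-diketone. The new centre C4a (expected mainly trans to the chain) does not matter, since it becomes sp2 in step 7.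

Step 7
Reactants: 12 tert-butyl N-[(2S)-4-{(1R,2S)-2-[(5R)-5-(TBSO)octyl]-6-oxocyclohexyl}-3-oxobutan-2-yl]carbamate
Product: 13 tert-butyl N-[(1S)-1-{(4S)-4-[(5R)-5-(TBSO)octyl]-4,5,6,7-tetrahydro-1-benzofuran-2-yl}ethyl]carbamate
Conditions: p-TsOH·H2O (5 mol%), 4 Å MS, toluene, 60 °C
Reagents that add atoms: none
Why: Paal–Knorr furan synthesis; cyclodehydration is driven by aromatisation and erases C4a, so both epimers of 12 converge. A catalytic amount of acid can remove no more than a trace of Boc.

Step 8
Reactants: 13 tert-butyl N-[(1S)-1-{(4S)-4-[(5R)-5-(TBSO)octyl]-4,5,6,7-tetrahydro-1-benzofuran-2-yl}ethyl]carbamate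
Product: 15 tert-butyl (2S,5S)-5-[(5R)-5-(TBSO)octyl]-8a-hydroxy-2-methyl-3-oxo-3,5,6,7,8,8a-hexahydroquinoline-1(2H)-carboxylate, via Z-enedione carbamate 14 (not isolated)
Conditions: mCPBA (1.1 equiv), CH2Cl2, 0 °C
Reagents that add atoms: 3-chloroperoxybenzoic acid, O=C(OO)c1cccc(Cl)c1
Why: Aza-Achmatowicz rearrangement: the peracid epoxidises the electron-rich trialkylfuran, the epoxy-dihydrofuran opens to the Z-ene-1,4-dione 14 (the furan α-carbons become the C3 and C8a carbonyls, the furan β,β-bond becomes C4=C4a, Z because of its ring origin), and the carbamate N–H adds to the C8a ketone to give hemiaminal 15. The closest known reaction type is the oxidative ring expansion of 5-alkylfurfuryl sulfonamides and carbamates to 6-alkyl-6-hydroxy-2H-pyridin-3(6H)-ones. Ring A is closed by 6-exo-trig attack of nitrogen on the C8a carbonyl; ring B is carried over unchanged from the tetrahydrobenzofuran. The only new stereocentre, the hemiaminal carbon C8a, is not controlled and need not be, because it is made planar again in step 9. The selectivity required is chemoselective oxidation of the furan, the only electron-rich π-system present; carbamate, silyl ether and the saturated chain should be inert to one equivalent of peracid at 0 °C. C2 and C5 should not epimerise under these cold, weakly acidic conditions. In one operation the step lays down the N1–C8a bond, the C3 oxygen and the C4=C4a unsaturation, that is, the flat ring A on which steps 9–11 place three hydrogens from one face.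

Step 9
Reactants: 15 tert-butyl (2S,5S)-5-[(5R)-5-(TBSO)octyl]-8a-hydroxy-2-methyl-3-oxo-3,5,6,7,8,8a-hexahydroquinoline-1(2H)-carboxylate
Product: 17 tert-butyl (2S,5S,8aR)-5-[(5R)-5-(TBSO)octyl]-2-methyl-3-oxo-3,5,6,7,8,8a-hexahydroquinoline-1(2H)-carboxylate, via N-acyliminium ion 16 (not isolated)
Conditions: Et3SiH, BF3·OEt2, CH2Cl2, −78 → −40 °C
Reagents that add atoms: none
Why: Ionic hydrogenation: BF3 ionises the hemiaminal (closed or open form) to the planar N-acyliminium ion 16, and hydride adds to C8a from the face opposite the C2 methyl (pseudoaxial to avoid A(1,3) strain with Boc) and the C5 chain (pseudoaxial to avoid A(1,3) strain with H4), so H8a ends cis to H2 and H5. Attack at C4 is not expected, because positive charge there would sit next to the ketone.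

Step 10
Reactants: 17 tert-butyl (2S,5S,8aR)-5-[(5R)-5-(TBSO)octyl]-2-methyl-3-oxo-3,5,6,7,8,8a-hexahydroquinoline-1(2H)-carboxylate
Product: 18 tert-butyl (2S,4aS,5S,8aR)-5-[(5R)-5-(TBSO)octyl]-2-methyl-3-oxooctahydroquinoline-1(2H)-carboxylate
Conditions: H2 (1 atm), Pd/C, EtOAc, rt
Reagents that add atoms: none
Why: Heterogeneous hydrogenation of the enone C4=C4a from the convex face, opposite the pseudoaxial C2 methyl and ring B (tilted to the same side through C8); H4a should end cis to H8a and H5, giving the cis ring fusion and the all-cis C8a/C4a/C5 triad.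

Step 11
Reactants: 18 tert-butyl (2S,4aS,5S,8aR)-5-[(5R)-5-(TBSO)octyl]-2-methyl-3-oxooctahydroquinoline-1(2H)-carboxylate
Product: 19 tert-butyl (2S,3S,4aS,5S,8aR)-5-[(5R)-5-(TBSO)octyl]-3-hydroxy-2-methyloctahydroquinoline-1(2H)-carboxylate
Conditions: LiBH(s-Bu)3 (L-Selectride), THF, −78 °C; aq. NH4Cl
Reagents that add atoms: none
Why: The bulky hydride attacks the C3 carbonyl anti to the axial C2 methyl of the N-Boc piperidinone chair, which should give the cis-2,3 (3S, equatorial) alcohol, as is usual for N-acyl-2-alkylpiperidin-3-ones.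

Step 12
Reactants: 19 tert-butyl (2S,3S,4aS,5S,8aR)-5-[(5R)-5-(TBSO)octyl]-3-hydroxy-2-methyloctahydroquinoline-1(2H)-carboxylate, 20 (2E,4E)-octa-2,4-dienoic acid
Product: 21 tert-butyl (2S,3R,4aS,5S,8aR)-5-[(5R)-5-(TBSO)octyl]-2-methyl-3-{[(2E,4E)-octa-2,4-dienoyl]oxy}octahydroquinoline-1(2H)-carboxylate
Conditions: 20, PPh3, DIAD, toluene, 0 °C → rt
Reagents that add atoms: none
Why: Mitsunobu esterification: the carboxylate displaces the oxyphosphonium group at C3 with inversion, so the one step turns 3S into 3R (2,3-trans) and installs the dienoate. The equatorial leaving group has no antiperiplanar hydrogen, which disfavours elimination, and axial attack passes only H4a.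

Step 13
Reactants: 21 tert-butyl (2S,3R,4aS,5S,8aR)-5-[(5R)-5-(TBSO)octyl]-2-methyl-3-{[(2E,4E)-octa-2,4-dienoyl]oxy}octahydroquinoline-1(2H)-carboxylate
Product: 22 lepadin H, (2S,3R,4aS,5S,8aR)-5-[(5R)-5-hydroxyoctyl]-2-methyldecahydroquinolin-3-yl (2E,4E)-octa-2,4-dienoate
Conditions: TFA/H2O (9:1), 0 °C → rt; aq. NaHCO3
Reagents that add atoms: none
Why: Acidolysis removes Boc (as isobutene and CO2) and the secondary TBS ether in one operation; the dienoate ester is stable to acid, and the amine stays protonated until the cold basic work-up, which limits O→N acyl transfer.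

## Compound list

1 | (2R)-2-propyloxirane | CCC[C@@H]1CO1 | starting material
2 | (4R)-oct-7-en-4-ol | C=CCC[C@H](O)CCC | intermediate
3 | tert-butyldimethyl{[(4R)-oct-7-en-4-yl]oxy}silane | C=CCC[C@H](O[Si](C)(C)C(C)(C)C)CCC | intermediate
4 | cyclohex-2-en-1-one | O=C1C=CCCC1 | starting material
5 | {(5R)-5-[(tert-butyldimethylsilyl)oxy]octyl}diethylborane | CCB(CC)CCCC[C@H](O[Si](C)(C)C(C)(C)C)CCC | intermediate (not isolated)
6 | bis{(5R)-5-[(tert-butyldimethylsilyl)oxy]octyl}zinc | CCC[C@@H](O[Si](C)(C)C(C)(C)C)CCCC[Zn]CCCC[C@H](O[Si](C)(C)C(C)(C)C)CCC | intermediate (not isolated)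
7 | {(5R)-5-[(tert-butyldimethylsilyl)oxy]octyl}zinc (3S)-3-{(5R)-5-[(tert-butyldimethylsilyl)oxy]octyl}cyclohex-1-en-1-olate | CCC[C@@H](O[Si](C)(C)C(C)(C)C)CCCC[Zn]OC1=C[C@@H](CCCC[C@H](O[Si](C)(C)C(C)(C)C)CCC)CCC1 | intermediate (not isolated)
8 | (3S)-3-{(5R)-5-[(tert-butyldimethylsilyl)oxy]octyl}-1-[(trimethylsilyl)oxy]cyclohex-1-ene | C[Si](C)(C)OC1=C[C@@H](CCCC[C@H](O[Si](C)(C)C(C)(C)C)CCC)CCC1 | intermediate
9 | tert-butyl N-[(2S)-1-[methoxy(methyl)amino]-1-oxopropan-2-yl]carbamate | C[C@H](NC(=O)OC(C)(C)C)C(=O)N(C)OC | starting material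
10 | tert-butyl N-[(2S)-3-oxobutan-2-yl]carbamate | C[C@H](NC(=O)OC(C)(C)C)C(C)=O | intermediate
11 | tert-butyl N-[(2S)-3-[(trimethylsilyl)oxy]but-3-en-2-yl]carbamate | C[C@H](NC(=O)OC(C)(C)C)C(=C)O[Si](C)(C)C | intermediate
12 | tert-butyl N-[(2S)-4-{(1R,2S)-2-[(5R)-5-[(tert-butyldimethylsilyl)oxy]octyl]-6-oxocyclohexyl}-3-oxobutan-2-yl]carbamate (expected major trans isomer; the 1-epimer is carried along) | C[C@H](NC(=O)OC(C)(C)C)C(=O)C[C@H]1C(=O)CCC[C@@H]1CCCC[C@H](O[Si](C)(C)C(C)(C)C)CCC | intermediate
13 | tert-butyl N-[(1S)-1-{(4S)-4-[(5R)-5-[(tert-butyldimethylsilyl)oxy]octyl]-4,5,6,7-tetrahydro-1-benzofuran-2-yl}ethyl]carbamate | C[C@H](NC(=O)OC(C)(C)C)c1cc2c(o1)CCC[C@@H]2CCCC[C@H](O[Si](C)(C)C(C)(C)C)CCC | intermediate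
14 | tert-butyl N-[(2S,4Z)-4-{(2S)-2-[(5R)-5-[(tert-butyldimethylsilyl)oxy]octyl]-6-oxocyclohexylidene}-3-oxobutan-2-yl]carbamate | C[C@H](NC(=O)OC(C)(C)C)C(=O)/C=C1\C(=O)CCC[C@@H]1CCCC[C@H](O[Si](C)(C)C(C)(C)C)CCC | intermediate (not isolated)
15 | tert-butyl (2S,5S)-5-{(5R)-5-[(tert-butyldimethylsilyl)oxy]octyl}-8a-hydroxy-2-methyl-3-oxo-3,5,6,7,8,8a-hexahydroquinoline-1(2H)-carboxylate (C8a epimers) | O=C1C=C2[C@@H](CCCC[C@H](O[Si](C)(C)C(C)(C)C)CCC)CCCC2(O)N(C(=O)OC(C)(C)C)[C@H]1C | intermediate
16 | (2S,5S)-1-(tert-butoxycarbonyl)-5-{(5R)-5-[(tert-butyldimethylsilyl)oxy]octyl}-2-methyl-3-oxo-2,3,5,6,7,8-hexahydroquinolin-1-ium | O=C1C=C2[C@@H](CCCC[C@H](O[Si](C)(C)C(C)(C)C)CCC)CCCC2=[N+](C(=O)OC(C)(C)C)[C@H]1C | intermediate (not isolated)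
17 | tert-butyl (2S,5S,8aR)-5-{(5R)-5-[(tert-butyldimethylsilyl)oxy]octyl}-2-methyl-3-oxo-3,5,6,7,8,8a-hexahydroquinoline-1(2H)-carboxylate | O=C1C=C2[C@@H](CCCC[C@H](O[Si](C)(C)C(C)(C)C)CCC)CCC[C@H]2N(C(=O)OC(C)(C)C)[C@H]1C | intermediate
18 | tert-butyl (2S,4aS,5S,8aR)-5-{(5R)-5-[(tert-butyldimethylsilyl)oxy]octyl}-2-methyl-3-oxooctahydroquinoline-1(2H)-carboxylate | O=C1C[C@H]2[C@@H](CCCC[C@H](O[Si](C)(C)C(C)(C)C)CCC)CCC[C@H]2N(C(=O)OC(C)(C)C)[C@H]1C | intermediate
19 | tert-butyl (2S,3S,4aS,5S,8aR)-5-{(5R)-5-[(tert-butyldimethylsilyl)oxy]octyl}-3-hydroxy-2-methyloctahydroquinoline-1(2H)-carboxylate | O[C@H]1C[C@H]2[C@@H](CCCC[C@H](O[Si](C)(C)C(C)(C)C)CCC)CCC[C@H]2N(C(=O)OC(C)(C)C)[C@H]1C | intermediate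
20 | (2E,4E)-octa-2,4-dienoic acid | CCC/C=C/C=C/C(=O)O | starting material
21 | tert-butyl (2S,3R,4aS,5S,8aR)-5-{(5R)-5-[(tert-butyldimethylsilyl)oxy]octyl}-2-methyl-3-{[(2E,4E)-octa-2,4-dienoyl]oxy}octahydroquinoline-1(2H)-carboxylate | CCC/C=C/C=C/C(=O)O[C@@H]1C[C@H]2[C@@H](CCCC[C@H](O[Si](C)(C)C(C)(C)C)CCC)CCC[C@H]2N(C(=O)OC(C)(C)C)[C@H]1C | intermediate
22 | lepadin H, (2S,3R,4aS,5S,8aR)-5-[(5R)-5-hydroxyoctyl]-2-methyldecahydroquinolin-3-yl (2E,4E)-octa-2,4-dienoate | CCC/C=C/C=C/C(=O)O[C@@H]1C[C@H]2[C@@H](CCCC[C@H](O)CCC)CCC[C@H]2N[C@H]1C | target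

## Step count and risks

Total step count: 13. Longest linear sequence: 11 steps (steps 1–3 and 6–13); steps 4 and 5 form the short branch.

**Step 8 (key step).** The ring may fail to close, because a carbamate nitrogen is a weak nucleophile toward a ketone, so the material may stay as the open Z-ene-dione 14. Acid may also isomerise 14 to the E form, which cannot cyclise, or the hemiaminal may ionise early, lose Boc and aromatise. The fallback gives up the alanine stereocentre and resets it from C5. It sets out from crude 14 and comes back at 19. N-Deprotection (TMSOTf, 2,6-lutidine; then MeOH) frees the amine, which condenses onto the C8a ketone and tautomerises to (5S)-5-{(5R)-5-[(tert-butyldimethylsilyl)oxy]octyl}-2-methyl-5,6,7,8-tetrahydroquinolin-3-ol F1. Hydrogenation of this 3-pyridinol (H2, 50 bar, Rh/Al2O3, AcOH) should deliver hydrogen to the face opposite the pseudoaxial C5 chain and give the all-cis (2S,3S,4aS,5S,8aR)-5-{(5R)-5-[(tert-butyldimethylsilyl)oxy]octyl}-2-methyldecahydroquinolin-3-ol F2. Boc2O then gives 19.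

**Step 6.** Homo-coupling of either enol silane, over-oxidation, erosion of the alanine centre through enolisation, or loss of the silyl ether in the acidic cerium medium may lower the return. The fallback replaces the radical union by an acyl-anion addition. It sets out from 8 and comes back at 12. Enol silane 8 and dimethylmethylideneammonium iodide (CH2Cl2) give the Mannich base (2S,3S)-2-[(dimethylamino)methyl]-3-{(5R)-5-[(tert-butyldimethylsilyl)oxy]octyl}cyclohexan-1-one F3. Quaternisation with MeI and elimination with NaHCO3 give (3S)-2-methylidene-3-{(5R)-5-[(tert-butyldimethylsilyl)oxy]octyl}cyclohexan-1-one F4. A Stetter reaction of F4 with commercial tert-butyl N-[(2S)-1-oxopropan-2-yl]carbamate (3-benzyl-5-(2-hydroxyethyl)-4-methylthiazolium chloride, Et3N, EtOH, 70 °C) forms the C3–C4 bond and gives 12.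

**Step 9.** Hydride may be delivered to the wrong face of C8a if the two pseudoaxial groups shield less than argued. BF3 may also cleave Boc, or the iminium ion may lose a proton instead of taking up hydride. The fallback sets C8a by catalytic cis-hydrogenation of an enamide and not by hydride capture. It sets out from 15 and comes back at 18. Dehydration (trifluoroacetic anhydride, 2,6-lutidine, CH2Cl2, 0 °C) gives the dienamide tert-butyl (2S,5S)-5-{(5R)-5-[(tert-butyldimethylsilyl)oxy]octyl}-2-methyl-3-oxo-3,5,6,7-tetrahydroquinoline-1(2H)-carboxylate F5. Hydrogenation of both C=C bonds (H2, Pd/C, EtOAc) from the face opposite the C2 methyl should give 18 directly.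

**Step 12.** The hindered carbinol may eliminate or fail to react with the weakly acidic dienoic acid, and the phosphine–azodicarboxylate betaine may add to the dienoate. The fallback separates inversion from acylation. It sets out from 19 and comes back at 21. Mitsunobu reaction with the more acidic 4-nitrobenzoic acid (PPh3, DIAD) gives tert-butyl (2S,3R,4aS,5S,8aR)-5-{(5R)-5-[(tert-butyldimethylsilyl)oxy]octyl}-2-methyl-3-[(4-nitrobenzoyl)oxy]octahydroquinoline-1(2H)-carboxylate F6. Methanolysis (K2CO3, MeOH) gives the trans-alcohol tert-butyl (2S,3R,4aS,5S,8aR)-5-{(5R)-5-[(tert-butyldimethylsilyl)oxy]octyl}-3-hydroxy-2-methyloctahydroquinoline-1(2H)-carboxylate F7. Acylation with 20 through the mixed anhydride (2,4,6-trichlorobenzoyl chloride, Et3N; then DMAP, toluene) gives 21 with retention.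

## Further compounds

F1 | step 8 | (5S)-5-{(5R)-5-[(tert-butyldimethylsilyl)oxy]octyl}-2-methyl-5,6,7,8-tetrahydroquinolin-3-ol | Cc1nc2CCC[C@H](CCCC[C@H](O[Si](C)(C)C(C)(C)C)CCC)c2cc1O
F2 | step 8 | (2S,3S,4aS,5S,8aR)-5-{(5R)-5-[(tert-butyldimethylsilyl)oxy]octyl}-2-methyldecahydroquinolin-3-ol | O[C@H]1C[C@H]2[C@@H](CCCC[C@H](O[Si](C)(C)C(C)(C)C)CCC)CCC[C@H]2N[C@H]1C
F3 | step 6 | (2S,3S)-2-[(dimethylamino)methyl]-3-{(5R)-5-[(tert-butyldimethylsilyl)oxy]octyl}cyclohexan-1-one | CN(C)C[C@H]1C(=O)CCC[C@@H]1CCCC[C@H](O[Si](C)(C)C(C)(C)C)CCC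
F4 | step 6 | (3S)-2-methylidene-3-{(5R)-5-[(tert-butyldimethylsilyl)oxy]octyl}cyclohexan-1-one | C=C1C(=O)CCC[C@@H]1CCCC[C@H](O[Si](C)(C)C(C)(C)C)CCC
F5 | step 9 | tert-butyl (2S,5S)-5-{(5R)-5-[(tert-butyldimethylsilyl)oxy]octyl}-2-methyl-3-oxo-3,5,6,7-tetrahydroquinoline-1(2H)-carboxylate | O=C1C=C2[C@@H](CCCC[C@H](O[Si](C)(C)C(C)(C)C)CCC)CCC=C2N(C(=O)OC(C)(C)C)[C@H]1C
F6 | step 12 | tert-butyl (2S,3R,4aS,5S,8aR)-5-{(5R)-5-[(tert-butyldimethylsilyl)oxy]octyl}-2-methyl-3-[(4-nitrobenzoyl)oxy]octahydroquinoline-1(2H)-carboxylate | O=C(O[C@@H]1C[C@H]2[C@@H](CCCC[C@H](O[Si](C)(C)C(C)(C)C)CCC)CCC[C@H]2N(C(=O)OC(C)(C)C)[C@H]1C)c1ccc(cc1)[N+](=O)[O-]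
F7 | step 12 | tert-butyl (2S,3R,4aS,5S,8aR)-5-{(5R)-5-[(tert-butyldimethylsilyl)oxy]octyl}-3-hydroxy-2-methyloctahydroquinoline-1(2H)-carboxylate | O[C@@H]1C[C@H]2[C@@H](CCCC[C@H](O[Si](C)(C)C(C)(C)C)CCC)CCC[C@H]2N(C(=O)OC(C)(C)C)[C@H]1C
A1 | alternative 1 | (2S,3R)-3-(benzyloxy)-2-methyl-2,3,4,6,7,8-hexahydroquinolin-5(1H)-one | O=C1CCCC2=C1C[C@@H](OCc1ccccc1)[C@H](C)N2
A2 | alternative 2 | methyl (2Z,5R,6S)-6-[(1E)-buta-1,3-dien-1-yl(tert-butoxycarbonyl)amino]-5-[(tert-butyldimethylsilyl)oxy]hept-2-enoate | C=C/C=C/N(C(=O)OC(C)(C)C)[C@@H](C)[C@H](O[Si](C)(C)C(C)(C)C)C/C=C\C(=O)OC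
A3 | alternative 2 | methyl (2S,3R,4aS,5S,8aR)-1-(tert-butoxycarbonyl)-3-[(tert-butyldimethylsilyl)oxy]-2-methyl-1,2,3,4,4a,5,6,8a-octahydroquinoline-5-carboxylate | CC(C)(C)[Si](C)(C)O[C@@H]1C[C@H]2[C@@H](C(=O)OC)CC=C[C@H]2N(C(=O)OC(C)(C)C)[C@H]1C
A4 | alternative 3 | (4R)-8-(3-hydroxy-2-methylquinolin-5-yl)oct-7-yn-4-ol | Cc1nc2cccc(C#CCC[C@H](O)CCC)c2cc1O
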